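**Retrosynthetic overview**
1. Dryocrassin ABBA (14) is symmetric about its central CH2, so it is cut there into two molecules of norflavaspidic acid AB (10) plus formaldehyde (hydroxymethylation, ortho-quinone methide, Michael addition).
2. The ring A–CH2–ring B bridge of 10 is cut next: intermolecular Michael addition of butyrylphloroglucinol (3) to the exocyclic methylene enetrione 9, released from the Mannich salt 8 of acetylfilicinic acid (6).
3. 6 comes from 2,4,6-trihydroxyacetophenone by dearomative gem-dimethylation; 3 comes from phloroglucinol by Friedel–Crafts butanoylation.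
4. No ring is closed by cyclisation: ring B is a phloroglucinol ring throughout, and ring A is made first (step 2) by dearomatising a phloroglucinol ring. The A–B bridge is then formed, and the B–B bridge last.

Assumption: the target SMILES has no stereocentre and no stereogenic double bond (the molecule is achiral), so no stereocontrol is needed; all triketone rings are drawn in the enol tautomer of the given SMILES.

**Step 1**
Reactants: 1 phloroglucinol (benzene-1,3,5-triol, dried); 2 butanoyl chloride
Product: 3 butyrylphloroglucinol, 1-(2,4,6-trihydroxyphenyl)butan-1-one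
Conditions: AlCl3 (4 equiv), PhNO2/CH2Cl2, 0 °C → 40 °C, 3 h; ice, 1 M HCl
Reagents that add atoms: butanoyl chloride (2), CCCC(Cl)=O
Why: Friedel–Crafts C-acylation of the very electron-rich arene, where the aluminium chelate of the product ketone deactivates the ring so that mono-acylation dominates; no stereocentre is formed.

**Step 2**
Reactants: 4 2,4,6-trihydroxyacetophenone (dried); 5 iodomethane
Product: 6 acetylfilicinic acid, 2-acetyl-3,5-dihydroxy-6,6-dimethylcyclohexa-2,4-dien-1-one
Conditions: NaOMe (3.0 equiv), MeI (2.2 equiv), MeOH, 0 °C → rt, 12 h; 1 M HCl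
Reagents that add atoms: iodomethane (5), CI
Why: dearomative twofold C-methylation of the acylphloroglucinol phenolate at one ring carbon gives the gem-dimethyl β-triketone, a strong vinylogous acid that is separated from mono- and trimethylated by-products by bicarbonate extraction and crystallisation; no stereocentre is formed.

**Step 3**
Reactants: 6 acetylfilicinic acid; 7 N,N-dimethylmethyleneiminium iodide (Eschenmoser's salt)
Product: 8 2-acetyl-4-[(dimethylamino)methyl]-3,5-dihydroxy-6,6-dimethylcyclohexa-2,4-dien-1-one hydroiodide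
Conditions: CH2=NMe2+ I− (1.1 equiv), dry MeCN, 0 °C → rt, 2 h; Et2O, filter
Reagents that add atoms: Eschenmoser's salt (7), C=[N+](C)C.[I-]
Why: intermolecular Mannich reaction at C-4, the only C–H nucleophilic carbon of the enolised triketone, run without base so that the amine stays protonated and does not eliminate during isolation; no stereocentre is formed.

**Step 4**
Reactants: 8 Mannich salt of acetylfilicinic acid; 3 butyrylphloroglucinol (3 equiv, excess recovered)
Product: 10 norflavaspidic acid AB, via methylene enetrione 9 (not isolated)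
Conditions: 3 (3.0 equiv), NaOMe (2.0 equiv), MeOH, 0 °C, 8 added over 1 h, then rt, 2 h; 1 M HCl
Reagents that add atoms: none
Why: NaOMe converts 8 into its betaine, which loses dimethylamine (E1cB) to the highly electrophilic enetrione 9, and the phenolate of 3 (in excess, so only one of its two equivalent positions reacts) adds through ring carbon in an intermolecular Michael addition followed by re-aromatisation; no stereocentre is formed.

**Step 5**
Reactants: 10 norflavaspidic acid AB (2 equiv); 11 formaldehyde
Product: 14 dryocrassin ABBA, via hydroxymethyl compound 12 (not isolated), via ortho-quinone methide 13 (not isolated)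
Conditions: 37% aq. CH2O (0.50 equiv), 1% aq. KOH (3 equiv), 0 °C → rt, 15 min; 1 M HCl to pH 2
Reagents that add atoms: formaldehyde (11), C=O
Why: ring B of 10 has a single free carbon, which is hydroxymethylated (aldol-type Lederer–Manasse addition) to 12, loses hydroxide to quinone methide 13 and is captured by a second phenolate of 10 in an intermolecular Michael addition, so with half an equivalent of formaldehyde only the symmetric dimer can form; no stereocentre is formed.

**Compound list**
1 | phloroglucinol (benzene-1,3,5-triol) | Oc1cc(O)cc(O)c1 | starting material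
2 | butanoyl chloride | CCCC(Cl)=O | starting material
3 | butyrylphloroglucinol, 1-(2,4,6-trihydroxyphenyl)butan-1-one | CCCC(=O)c1c(O)cc(O)cc1O | intermediate
4 | 2,4,6-trihydroxyacetophenone, 1-(2,4,6-trihydroxyphenyl)ethan-1-one | CC(=O)c1c(O)cc(O)cc1O | starting material
5 | iodomethane | CI | starting material
6 | acetylfilicinic acid, 2-acetyl-3,5-dihydroxy-6,6-dimethylcyclohexa-2,4-dien-1-one | CC(=O)C1=C(O)C=C(O)C(C)(C)C1=O | intermediate
7 | N,N-dimethylmethyleneiminium iodide (Eschenmoser's salt) | C=[N+](C)C.[I-] | starting material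
8 | 2-acetyl-4-[(dimethylamino)methyl]-3,5-dihydroxy-6,6-dimethylcyclohexa-2,4-dien-1-one hydroiodide | CC(=O)C1=C(O)C(C[NH+](C)C)=C(O)C(C)(C)C1=O.[I-] | intermediate
9 | 2-acetyl-3-hydroxy-6,6-dimethyl-4-methylidenecyclohex-2-ene-1,5-dione (methylene enetrione, formed and consumed in the flask) | C=C1C(=O)C(C)(C)C(=O)C(C(C)=O)=C1O | intermediate
10 | norflavaspidic acid AB, 2-acetyl-4-[(3-butanoyl-2,4,6-trihydroxyphenyl)methyl]-3,5-dihydroxy-6,6-dimethylcyclohexa-2,4-dien-1-one | CCCC(=O)c1c(O)cc(O)c(CC2=C(O)C(C)(C)C(=O)C(C(C)=O)=C2O)c1O | intermediate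
11 | formaldehyde (37% aqueous solution) | C=O | starting material
12 | 2-acetyl-4-{[3-butanoyl-2,4,6-trihydroxy-5-(hydroxymethyl)phenyl]methyl}-3,5-dihydroxy-6,6-dimethylcyclohexa-2,4-dien-1-one (formed and consumed in the flask) | CCCC(=O)c1c(O)c(CO)c(O)c(CC2=C(O)C(C)(C)C(=O)C(C(C)=O)=C2O)c1O | intermediate
13 | 2-acetyl-4-[(3-butanoyl-2,4-dihydroxy-5-methylidene-6-oxocyclohexa-1,3-dien-1-yl)methyl]-3,5-dihydroxy-6,6-dimethylcyclohexa-2,4-dien-1-one (ortho-quinone methide of ring B, formed and consumed in the flask) | CCCC(=O)C1=C(O)C(=C)C(=O)C(CC2=C(O)C(C)(C)C(=O)C(C(C)=O)=C2O)=C1O | intermediate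
14 | dryocrassin ABBA, bis{3-butanoyl-5-[(5-acetyl-2,6-dihydroxy-3,3-dimethyl-4-oxocyclohexa-1,5-dien-1-yl)methyl]-2,4,6-trihydroxyphenyl}methane | CCCC(=O)c1c(O)c(CC2=C(O)C(C)(C)C(=O)C(C(C)=O)=C2O)c(O)c(Cc2c(O)c(CC3=C(O)C(C)(C)C(=O)C(C(C)=O)=C3O)c(O)c(C(=O)CCC)c2O)c1O | target

**Total step count:** 5.
**Longest linear sequence:** 4 steps (4 → 6 → 8 → 10 → 14; steps 2, 3, 4 and 5).

**Three steps most likely to fail**

Step 3 (Mannich salt of the triketone). The risk is that 8 eliminates during isolation and is captured by unreacted 6, giving the ring A–CH2–ring A dimer. The fallback exchanges the roles of the two partners and sets out from 3. Slow addition of 7 (1.0 equiv, MeCN, −20 °C) to 3 gives the phenolic Mannich salt 1-{3-[(dimethylamino)methyl]-2,4,6-trihydroxyphenyl}butan-1-one hydroiodide F1, a robust class of compound. F1 is then warmed with 6 (2 equiv) and NaOMe (3 equiv) in MeOH at 40 °C. This releases the ring B ortho-quinone methide 2-butanoyl-3,5-dihydroxy-6-methylidenecyclohexa-2,4-dien-1-one F2 in the flask, and the enolate of 6 adds to it through C-4 in a Michael reaction. The fallback comes back to the route at 10 and needs neither 8 nor 9.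

Step 4 (mono-selective Michael coupling). The risk is twofold alkylation of 3 (ring A–CH2–ring B–CH2–ring A) or self-reaction of 9. The fallback builds the central bridge first, so that each ring B has only one free position when ring A is attached. It sets out from 3 (4 equiv), which with 11 (1 equiv) in 1% aq. KOH at 0 °C gives the hydroxymethyl ketone 1-[2,4,6-trihydroxy-3-(hydroxymethyl)phenyl]butan-1-one F3. F3 loses hydroxide to the same quinone methide F2 and is captured by 3 to give methylenebis(butyrylphloroglucinol) F4. The statistical step now falls on one-step material, and excess 3 is recovered. F4 is then treated with 8 (2.3 equiv) and NaOMe in MeOH as in step 4, so that two molecules of 9 are taken up one after the other, through the mono-adduct ring A–CH2–ring B–CH2–ring B F5. The fallback comes back to the route at 14 and leaves out 10 and step 5.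

Step 5 (alkaline formaldehyde dimerisation). The risk is exchange of methylene bridges in aqueous alkali, or incomplete conversion of 12. The fallback makes the last bridge in two controlled stages without aqueous alkali and sets out from 10. Treatment with 7 (1.1 equiv, MeCN, 0 °C) aminomethylates the only free position of ring B to give the Mannich salt 2-acetyl-4-({3-butanoyl-5-[(dimethylamino)methyl]-2,4,6-trihydroxyphenyl}methyl)-3,5-dihydroxy-6,6-dimethylcyclohexa-2,4-dien-1-one hydroiodide F6. F6 is then warmed with one further equivalent of 10 and NaOMe (4 equiv) in MeOH at 40 °C. It loses dimethylamine to the quinone methide 13, which is captured by the phenolate of 10 in a Michael addition. The fallback comes back to the route at 14.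

**Further compounds**
F1 | step 3 | 1-{3-[(dimethylamino)methyl]-2,4,6-trihydroxyphenyl}butan-1-one hydroiodide | CCCC(=O)c1c(O)cc(O)c(C[NH+](C)C)c1O.[I-]
F2 | step 3 | 2-butanoyl-3,5-dihydroxy-6-methylidenecyclohexa-2,4-dien-1-one | CCCC(=O)C1=C(O)C=C(O)C(=C)C1=O
F3 | step 4 | 1-[2,4,6-trihydroxy-3-(hydroxymethyl)phenyl]butan-1-one | CCCC(=O)c1c(O)cc(O)c(CO)c1O
F4 | step 4 | methylenebis(butyrylphloroglucinol), 1,1'-[methylenebis(2,4,6-trihydroxybenzene-3,1-diyl)]di(butan-1-one) | CCCC(=O)c1c(O)cc(O)c(Cc2c(O)cc(O)c(C(=O)CCC)c2O)c1O
F5 | step 4 | 2-acetyl-4-({3-butanoyl-5-[(3-butanoyl-2,4,6-trihydroxyphenyl)methyl]-2,4,6-trihydroxyphenyl}methyl)-3,5-dihydroxy-6,6-dimethylcyclohexa-2,4-dien-1-one | CCCC(=O)c1c(O)cc(O)c(Cc2c(O)c(CC3=C(O)C(C)(C)C(=O)C(C(C)=O)=C3O)c(O)c(C(=O)CCC)c2O)c1O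
F6 | step 5 | 2-acetyl-4-({3-butanoyl-5-[(dimethylamino)methyl]-2,4,6-trihydroxyphenyl}methyl)-3,5-dihydroxy-6,6-dimethylcyclohexa-2,4-dien-1-one hydroiodide | CCCC(=O)c1c(O)c(C[NH+](C)C)c(O)c(CC2=C(O)C(C)(C)C(=O)C(C(C)=O)=C2O)c1O.[I-]
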